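In benzofuran numbering, quaternary C3a, shared by the lactone ring and the cyclohexenone ring, carries two arms of identical build, C3–C2(=O) and C4–C5(=O), while the oxygenated carbons C5 and C7a are 1,4-related. Everything therefore rests on cutting C5–C6. The precursor is an achiral keto dialdehyde: C3a bears farnesyl, an acryloyl group (C7a, C7, C6) and two CH2CHO arms. A chiral triazolylidene turns one enantiotopic formyl group into an acyl anion equivalent that adds to C6. This single operation closes the carbocycle, installs the 1,4-diketone and fixes C3a. Aldehyde oxidation, enol lactonisation at C7a and alkene migration then complete the lactone ring and C7a.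

Key step: step 8

Conventions: farnesyl = (2E,6E)-3,7,11-trimethyldodeca-2,6,10-trien-1-yl. Atom labels (O1, C2, C3, C3a, C4–C7, C7a, C1') follow the benzofuran numbering of the target in all compounds.

Assumption: no precedent predicts the sense of induction of the carbene in step 8. The two enantiomers of the salt are equally available, and the route is written for the one that delivers (S)-14 in a first screen.

Remark on descriptors: C3a keeps one spatial arrangement from the ring closure to the target. It reads S in the keto aldehyde and R from the keto acid onwards only because the CIP ranking of the two arms changes.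

Design remarks:
- The precursor stays unprotected but is released last, under neutral and non-aqueous conditions, and is used at once.
- Ring size does not exclude three side paths: an acyloin between the two arms, carbene addition to C6 followed by closure of C7 onto a formyl group, and a later crossed benzoin of the spectator aldehyde with the new C5 ketone.
- These paths are met by an electron-poor carbene, no free base, high dilution and immediate oxidation of the crude product.

Step 1
Reactants: 1 methyl cyclopent-3-ene-1-carboxylate
Product: 2 methyl (3R,4S)-3,4-dihydroxycyclopentane-1-carboxylate (meso cis-diol, hydroxyls trans to the ester)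
Conditions: OsO4 (1 mol %), NMO (1.3 equiv), acetone/H2O, rt
Reagents that add atoms: osmium tetroxide (oxygen carrier) O=[Os](=O)(=O)=O; N-methylmorpholine N-oxide C[N+]1([O-])CCOCC1; water O
Why: Upjohn dihydroxylation: the concerted suprafacial [3+2] addition of OsO4 sets the two carbinol centres cis to each other (meso) on the face away from the ester, and running it before farnesyl is present means no other alkene competes.

Step 2
Reactants: 2 methyl (3R,4S)-3,4-dihydroxycyclopentane-1-carboxylate
Product: 3 methyl (3aR,6aS)-2,2-dimethyltetrahydro-4H-cyclopenta[d][1,3]dioxole-5-carboxylate (meso acetonide)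
Conditions: Me2C(OMe)2, TsOH·H2O (2 mol %), acetone, rt
Reagents that add atoms: 2,2-dimethoxypropane COC(C)(C)OC
Why: Acid-catalysed transketalisation (acetonide formation) ties the cis-diol into a dioxolane that tolerates the amide base and Grignard reagents of steps 3 to 5 and touches no stereocentre.

Step 3
Reactants: 3 acetonide ester; 4 (E,E)-farnesyl bromide
Product: 6 methyl (3aR,6aS)-5-farnesyl-2,2-dimethyltetrahydro-4H-cyclopenta[d][1,3]dioxole-5-carboxylate (achiral, farnesyl anti to the dioxolane oxygens), via lithium enolate 5 (not isolated)
Conditions: LiN(iPr)2 (commercial solution, 1.1 equiv), THF, −78 °C; then 4, DMPU, −78 → 0 °C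
Reagents that add atoms: (E,E)-farnesyl bromide 4 CC(C)=CCC/C(C)=C/CC/C(C)=C/CBr
Why: Ester enolate alkylation: SN2 displacement at the primary allylic bromide keeps the E alkenes and builds the quaternary carbon from the convex face, a relative configuration of no consequence because this carbon turns prochiral in step 7.

Step 4
Reactants: 6 farnesylated ester
Product: 7 (3aR,6aS)-5-farnesyl-N-methoxy-N,2,2-trimethyltetrahydro-4H-cyclopenta[d][1,3]dioxole-5-carboxamide
Conditions: MeNH(OMe)·HCl (3 equiv), iPrMgCl (6 equiv), THF, −20 °C → rt
Reagents that add atoms: N,O-dimethylhydroxylamine hydrochloride CNOC.Cl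
Why: Weinreb amide synthesis from an ester: the small, strongly nucleophilic magnesium amide attacks a methyl ester that has no alpha hydrogen and sits on a tied-back cyclopentane, so acyl substitution is the only open path.

Step 5
Reactants: 7 Weinreb amide; 8 vinylmagnesium bromide
Product: 10 1-[(3aR,6aS)-5-farnesyl-2,2-dimethyltetrahydro-4H-cyclopenta[d][1,3]dioxol-5-yl]prop-2-en-1-one, via magnesium hemiaminal 9 (not isolated)
Conditions: 8 (2.5 equiv), THF, 0 °C → rt; inverse quench into cold 1 M HCl/Et2O
Reagents that add atoms: vinylmagnesium bromide 8 C=C[Mg]Br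
Why: Weinreb ketone synthesis: chelated hemiaminal 9 survives until the quench, so neither a second 1,2-addition nor a conjugate addition can occur, and pouring into cold acid protonates the released amine before it can add to the vinyl ketone.

Step 6
Reactants: 10 vinyl ketone acetonide
Product: 11 1-[(3R,4S)-1-farnesyl-3,4-dihydroxycyclopentyl]prop-2-en-1-one (achiral cis-diol)
Conditions: AcOH/H2O 4:1, BHT (trace), 50 °C
Reagents that add atoms: none
Why: Acid-catalysed acetal hydrolysis in a weak carboxylic acid is too mild to protonate the trisubstituted farnesyl alkenes or to hydrate the hindered enone, and the radical inhibitor suppresses polymerisation.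

Step 7
Reactants: 11 diol vinyl ketone
Product: 12 3-acryloyl-3-farnesylpentanedial (achiral)
Conditions: NaIO4 on silica gel, CH2Cl2, rt; filter, dry azeotropically with toluene, use at once
Reagents that add atoms: none
Why: Malaprade glycol cleavage through the cyclic periodate ester of the cis-diol is neutral, leaves alkenes and enone alone and allows isolation by filtration, and the ring stereocentres vanish so that 12 has two enantiotopic CH2CHO arms.

Step 8
Reactants: 12 3-acryloyl-3-farnesylpentanedial
Product: 14 (S)-2-(1-farnesyl-2,5-dioxocyclohexyl)acetaldehyde, via enaminol 13 (not isolated)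
Conditions: cis-2-(pentafluorophenyl)-5a,10b-dihydro-4H,6H-indeno[2,1-b][1,2,4]triazolo[4,3-d][1,4]oxazin-2-ium tetrafluoroborate (20 mol %, from the enantiomeric series that gives (S)-14), KN(SiMe3)2 (18 mol %), 4 Å MS, toluene (0.01 M), 23–45 °C, Ar; crude product taken on directly
Reagents that add atoms: none
Why: Proposed new method: either formyl group of 12 can take up the free triazolylidene in a reversible addition, a proton shift gives enaminol 13 (the acyl anion equivalent at C5), C5 attacks the terminal carbon C6 of the acryloyl unit in its s-trans rotamer, and protonation at C7 followed by expulsion of the carbene leaves the C5/C7a 1,4-diketone. The closest known reaction types are enantioselective intramolecular Stetter reactions of aliphatic aldehydes, which are exo closures, and Stetter desymmetrisations in which one aldehyde chooses between two enantiotopic acceptor alkenes; an endo closure in which the catalyst chooses between two aldehydes has not been shown. The one new ring (C3a–C4–C5–C6–C7–C7a) closes 6-endo-trig through the C5–C6 bond, a mode allowed by the Baldwin rules and followed by stabilised carbanions in the second stage of double Michael annulations of divinyl ketones. C3a is the only new stereocentre and is controlled by the catalyst: the indane wall fixes which face of the enaminol is open and with it the sense of the chair-like transition state, in which farnesyl and the spectator CH2CHO arm must divide one axial and one equatorial site on C3a, and the slimmer formylmethyl arm, which can also accept a hydrogen bond from the enaminol OH in toluene, is expected to take the axial site next to the azolium. The step needs selection between enantiotopic aldehyde groups and preference for conjugate addition over acyloin, aldol and Baylis–Hillman-type paths; the substrate secures this because the two diastereomeric enaminols interconvert through 12 faster than the irreversible C–C bond formation, the five-membered acyloin between the arms can revert, enolate closures would have to form rings of three or four atoms or run 5-endo-trig, and the farnesyl alkenes are not acceptors. An electron-poor carbene whose addition to the enone is reversible, no base beyond the carbene, high dilution and immediate oxidation of crude 14 are chosen against oligomerisation and against a later crossed benzoin of the spectator aldehyde with the new C5 ketone.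

Step 9
Reactants: 14 (S)-2-(1-farnesyl-2,5-dioxocyclohexyl)acetaldehyde
Product: 15 (R)-2-(1-farnesyl-2,5-dioxocyclohexyl)acetic acid
Conditions: NaClO2, NaH2PO4, 2-methylbut-2-ene (30 equiv), tBuOH/THF/H2O, 0 °C → rt
Reagents that add atoms: sodium chlorite [Na+].[O-]Cl=O
Why: Pinnick oxidation is selective for the aldehyde and leaves the ketones untouched, the large excess of 2-methylbut-2-ene intercepts HOCl before it can chlorinate the farnesyl alkenes, and quaternary C3a cannot epimerise.

Step 10
Reactants: 15 (R)-keto acid
Product: 16 (3aR)-3a-farnesyl-3a,4-dihydro-1-benzofuran-2,5(3H,6H)-dione (C7=C7a enol lactone)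
Conditions: Ac2O, NaOAc, 100 °C; evaporate with toluene, short dry silica plug
Reagents that add atoms: none
Why: Classical enol lactonisation of a gamma-keto acid (pseudo-acid acetate or mixed anhydride, then loss of acetic acid): the C7a ketone can enolise only towards C7 because C3a is quaternary, and a lactone to C5 would need a bridgehead alkene, so only one enol lactone is possible.

Step 11
Reactants: 16 enol lactone
Product: 17 (3aR,7aR)-3a-farnesyl-3a,7a-dihydro-1-benzofuran-2,5(3H,4H)-dione (target, cis-fused)
Conditions: DBU (0.1 equiv), dry CH2Cl2 (0.02 M), 0 °C → rt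
Reagents that add atoms: none
Why: Base-catalysed prototropic shift of a beta,gamma-unsaturated ketone into conjugation: DBU removes the doubly activated C6 proton, and reprotonation of the extended enolate at C7a under equilibrating conditions gives the conjugated enone with the less strained cis fusion, the proton arriving on the farnesyl face because O1 is tethered through C2–C3 to the opposite face of C3a.

Compound list
1 | methyl cyclopent-3-ene-1-carboxylate | COC(=O)C1CC=CC1 | starting material
2 | methyl (3R,4S)-3,4-dihydroxycyclopentane-1-carboxylate, diol trans to ester | COC(=O)[C@H]1C[C@H](O)[C@H](O)C1 | intermediate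
3 | methyl (3aR,6aS)-2,2-dimethyltetrahydro-4H-cyclopenta[d][1,3]dioxole-5-carboxylate | COC(=O)[C@H]1C[C@@H]2OC(C)(C)O[C@@H]2C1 | intermediate
4 | (E,E)-farnesyl bromide | CC(C)=CCC/C(C)=C/CC/C(C)=C/CBr | starting material
5 | lithium enolate of 3 | COC(O[Li])=C1C[C@@H]2OC(C)(C)O[C@@H]2C1 | intermediate
6 | methyl (3aR,6aS)-5-farnesyl-2,2-dimethyltetrahydro-4H-cyclopenta[d][1,3]dioxole-5-carboxylate | CC(C)=CCC/C(C)=C/CC/C(C)=C/C[C@@]1(C(=O)OC)C[C@@H]2OC(C)(C)O[C@@H]2C1 | intermediate
7 | Weinreb amide of 6 | CC(C)=CCC/C(C)=C/CC/C(C)=C/C[C@@]1(C(=O)N(C)OC)C[C@@H]2OC(C)(C)O[C@@H]2C1 | intermediate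
8 | vinylmagnesium bromide | C=C[Mg]Br | starting material
9 | bromomagnesium hemiaminal from 7 and 8 (carbinol carbon racemic) | CC(C)=CCC/C(C)=C/CC/C(C)=C/C[C@@]1(C(O[Mg]Br)(C=C)N(C)OC)C[C@@H]2OC(C)(C)O[C@@H]2C1 | intermediate
10 | 1-[(3aR,6aS)-5-farnesyl-2,2-dimethyltetrahydro-4H-cyclopenta[d][1,3]dioxol-5-yl]prop-2-en-1-one | CC(C)=CCC/C(C)=C/CC/C(C)=C/C[C@@]1(C(=O)C=C)C[C@@H]2OC(C)(C)O[C@@H]2C1 | intermediate
11 | 1-[(3R,4S)-1-farnesyl-3,4-dihydroxycyclopentyl]prop-2-en-1-one | CC(C)=CCC/C(C)=C/CC/C(C)=C/C[C@@]1(C(=O)C=C)C[C@H](O)[C@H](O)C1 | intermediate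
12 | 3-acryloyl-3-farnesylpentanedial | CC(C)=CCC/C(C)=C/CC/C(C)=C/CC(CC=O)(CC=O)C(=O)C=C | intermediate
13 | enaminol formed from the carbene and the formyl group that becomes C5 (enol geometry open; the structure does not show the hand of the carbene) | CC(C)=CCC/C(C)=C/CC/C(C)=C/C[C@@](CC=O)(C(=O)C=C)CC(O)=C1N(c2c(F)c(F)c(F)c(F)c2F)N=C2COC3Cc4ccccc4C3N12 | intermediate
14 | (S)-2-(1-farnesyl-2,5-dioxocyclohexyl)acetaldehyde | CC(C)=CCC/C(C)=C/CC/C(C)=C/C[C@]1(CC=O)CC(=O)CCC1=O | intermediate
15 | (R)-2-(1-farnesyl-2,5-dioxocyclohexyl)acetic acid | CC(C)=CCC/C(C)=C/CC/C(C)=C/C[C@]1(CC(=O)O)CC(=O)CCC1=O | intermediate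
16 | (3aR)-3a-farnesyl-3a,4-dihydro-1-benzofuran-2,5(3H,6H)-dione | CC(C)=CCC/C(C)=C/CC/C(C)=C/C[C@]12CC(=O)CC=C1OC(=O)C2 | intermediate
17 | (3aR,7aR)-3a-farnesyl-3a,7a-dihydro-1-benzofuran-2,5(3H,4H)-dione | CC(C)=CCC/C(C)=C/CC/C(C)=C/C[C@]12CC(=O)C=C[C@H]1OC(=O)C2 | target

Total step count: 11. Longest linear sequence: 11 steps (1 to 17).

Steps most likely to fail

1) Step 8.
- What may go wrong: the enaminol may close onto the second formyl group faster than it reaches C6.
- The carbene may add to C6 itself and start a Baylis–Hillman-type closure or chain growth.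
- Discrimination between farnesyl and the spectator arm in the transition state may be too weak for useful enantioselection.
- The spectator aldehyde may react on with the new ketone.
- Fallback (known chemistry): give up the desymmetrisation and set C3a by a chiral-imine Michael addition on a preformed ring. The fallback sets out from farnesyl bromide 4. The lithium enolate (LiN(iPr)2, THF, −78 °C) of commercial 1,4-dioxaspiro[4.5]decan-8-one is alkylated with 4 to racemic 7-farnesyl-1,4-dioxaspiro[4.5]decan-8-one F1. Condensation with (S)-1-phenylethylamine (toluene, 4 Å MS) gives the N-(1-phenylethyl) imine F2. Its more substituted secondary enamine tautomer adds to freshly prepared nitroethylene on the face left open by the phenyl group, which gives the quaternary nitroethyl imine F3. The (S)-amine is chosen by analogy with the established sense for 2-alkylcyclohexanones. Aqueous AcOH hydrolyses F3 to (S)-7-farnesyl-7-(2-nitroethyl)-1,4-dioxaspiro[4.5]decan-8-one F4. A Nef reaction (NaOMe, then TiCl3 in NH4OAc buffer) gives (S)-2-(7-farnesyl-8-oxo-1,4-dioxaspiro[4.5]decan-7-yl)acetaldehyde F5. PPTS in wet acetone then removes the dioxolane, and the fallback returns to the route at 14.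

2) Step 10.
- What may go wrong: the extended enolate formed at the doubly activated C6 position may be acetylated on its C5 oxygen.
- The acid may be trapped as a bridged pseudo-ester at C5.
- The enol lactone may hydrolyse on handling.
- The position of the equilibrium in step 11 is untested.
- Fallback: replace the redox-neutral endgame by a reduction–oxidation sequence. It sets out from 15 and bypasses 16. NaBH4 in MeOH reduces both ketones. On acidification with citric acid, the C7a alcohol that lies cis to the acetic acid arm lactonises to (3aR,7aR)-3a-farnesyl-5-hydroxyhexahydro-1-benzofuran-2(3H)-one F6 (C5 epimers). The hydroxy acid of opposite C7a configuration stays open, is removed by base extraction and can be re-oxidised. Dess–Martin periodinane gives (3aR,7aR)-3a-farnesyltetrahydro-1-benzofuran-2,5(3H,4H)-dione F7. LiN(SiMe3)2 and Me3SiCl at −78 °C give the C5=C6 trimethylsilyl enol ether F8. Saegusa–Ito oxidation with Pd(OAc)2 in MeCN can place the alkene only at C6–C7, because C3a carries no hydrogen, and the fallback returns to the route at 17.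

3) Step 4.
- What may go wrong: acyl substitution at the neopentyl-type carbonyl may be slow, and forcing conditions may cleave the N–O bond of the amide once it forms.
- Fallback: exchange acyl substitution for a redox and 1,2-addition sequence. It sets out from 6. LiAlH4 in Et2O gives the primary alcohol [(3aR,6aS)-5-farnesyl-2,2-dimethyltetrahydro-4H-cyclopenta[d][1,3]dioxol-5-yl]methanol F9. Dess–Martin periodinane gives the non-enolisable carbaldehyde F10. Vinylmagnesium bromide 8 adds to give the racemic allylic alcohol F11. A second Dess–Martin oxidation returns to the route at 10.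

Further compounds
F1 | step 8 | racemic 7-farnesyl-1,4-dioxaspiro[4.5]decan-8-one | CC(C)=CCC/C(C)=C/CC/C(C)=C/CC1CC2(CCC1=O)OCCO2
F2 | step 8 | N-[(S)-1-phenylethyl] imine of F1 | CC(C)=CCC/C(C)=C/CC/C(C)=C/CC1CC2(CCC1=N[C@@H](C)c3ccccc3)OCCO2
F3 | step 8 | (7S)-7-farnesyl-7-(2-nitroethyl)-N-[(S)-1-phenylethyl]-1,4-dioxaspiro[4.5]decan-8-imine | CC(C)=CCC/C(C)=C/CC/C(C)=C/C[C@]1(CC[N+](=O)[O-])CC2(CCC1=N[C@@H](C)c3ccccc3)OCCO2
F4 | step 8 | (S)-7-farnesyl-7-(2-nitroethyl)-1,4-dioxaspiro[4.5]decan-8-one | CC(C)=CCC/C(C)=C/CC/C(C)=C/C[C@]1(CC[N+](=O)[O-])CC2(CCC1=O)OCCO2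
F5 | step 8 | (S)-2-(7-farnesyl-8-oxo-1,4-dioxaspiro[4.5]decan-7-yl)acetaldehyde | CC(C)=CCC/C(C)=C/CC/C(C)=C/C[C@]1(CC=O)CC2(CCC1=O)OCCO2
F6 | step 10 | (3aR,7aR)-3a-farnesyl-5-hydroxyhexahydro-1-benzofuran-2(3H)-one (C5 epimers) | CC(C)=CCC/C(C)=C/CC/C(C)=C/C[C@]12CC(O)CC[C@H]1OC(=O)C2
F7 | step 10 | (3aR,7aR)-3a-farnesyltetrahydro-1-benzofuran-2,5(3H,4H)-dione | CC(C)=CCC/C(C)=C/CC/C(C)=C/C[C@]12CC(=O)CC[C@H]1OC(=O)C2
F8 | step 10 | (3aR,7aR)-3a-farnesyl-5-(trimethylsilyloxy)-3a,4,7,7a-tetrahydro-1-benzofuran-2(3H)-one | CC(C)=CCC/C(C)=C/CC/C(C)=C/C[C@]12CC(O[Si](C)(C)C)=CC[C@H]1OC(=O)C2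
F9 | step 4 | [(3aR,6aS)-5-farnesyl-2,2-dimethyltetrahydro-4H-cyclopenta[d][1,3]dioxol-5-yl]methanol | CC(C)=CCC/C(C)=C/CC/C(C)=C/C[C@@]1(CO)C[C@@H]2OC(C)(C)O[C@@H]2C1
F10 | step 4 | (3aR,6aS)-5-farnesyl-2,2-dimethyltetrahydro-4H-cyclopenta[d][1,3]dioxole-5-carbaldehyde | CC(C)=CCC/C(C)=C/CC/C(C)=C/C[C@@]1(C=O)C[C@@H]2OC(C)(C)O[C@@H]2C1
F11 | step 4 | 1-[(3aR,6aS)-5-farnesyl-2,2-dimethyltetrahydro-4H-cyclopenta[d][1,3]dioxol-5-yl]prop-2-en-1-ol (carbinol racemic) | CC(C)=CCC/C(C)=C/CC/C(C)=C/C[C@@]1(C(O)C=C)C[C@@H]2OC(C)(C)O[C@@H]2C1
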